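The target is cut at C7=C8 and C7′=C8′ into crocetin dialdehyde and two C15 benzothiazolyl sulfones, and each ring at the bond between ring carbon C2 and its side-chain CH2. The key step exploits that C2, flanked by the gem-dimethyl carbon C1, is the β-carbon of an enone once a temporary carbonyl sits at C4 of ring A or ring B: copper-catalysed enantioselective addition of (1,3-dioxolan-2-ylmethyl)magnesium bromide to the disubstituted enone of one achiral cyclohexa-2,5-dienone forms that bond and sets C2, each ligand antipode serving one ring. The dienone already carries C1, the C5 methyl, the C5=C6 alkene and C7 as a 4-methoxybenzyl ether.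

Key step: step 6

Remarks on the chemistry
- Ring atoms carry carotenoid numbers (C1 gem-dimethyl, C2 stereocentre, C4 temporary carbonyl carbon, C5 methyl-bearing, C6, exocyclic C7); primed numbers belong to the ring B (diol) end; the target is read as (2R,2′S), all-E.
- The sense of induction of the ferrocenyl diphosphine on dienone 11 has to be established in a first run; one enantiomer of the ligand is used for the (5S) series and its antipode for the (5R) series.
- The C7 oxygen is carried as a 4-methoxybenzyl ether and not as an acetal-type ether such as methoxymethyl: it survives the aqueous acid that unmasks the side-chain dioxolane and is removed oxidatively under neutral conditions that spare silyl ethers, the prenyl group and the ionisable allylic C7–O bond.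
- 1,3-Dihydroxyacetone (32) is used as its commercial dimer, which reacts as the monomer.

**Dienone (steps 1–5)**

Step 1
Reactants: 1 4,4-dimethylcyclohexane-1,3-dione
Product: 2 2,4,4-trimethylcyclohexane-1,3-dione
Conditions: MeI (1.1 equiv), NaOH (1.0 equiv), H2O/1,4-dioxane, 65 °C
Reagents that add atoms: iodomethane, CI
Why: C-alkylation of the 1,3-dione enolate at the doubly activated C2 should dominate in aqueous base, where hydrogen bonding to the enolate oxygens suppresses O-methylation.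

Step 2
Reactants: 2 2,4,4-trimethylcyclohexane-1,3-dione
Product: 3 2,6,6-trimethyl-3-(2-methylpropoxy)cyclohex-2-en-1-one
Conditions: i-BuOH, TsOH·H2O (cat.), toluene, reflux (Dean–Stark)
Reagents that add atoms: 2-methylpropan-1-ol, CC(C)CO
Why: Acid-catalysed vinylogous ester formation with azeotropic removal of water; the alcohol should condense at the carbonyl remote from the gem-dimethyl group, leaving the hindered carbonyl free for step 4.

Step 3
Reactants: 4 (4-methoxyphenyl)methanol; 5 tributyl(iodomethyl)stannane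
Product: 6 tributyl{[(4-methoxybenzyl)oxy]methyl}stannane
Conditions: NaH, THF/DMF, 0 °C → rt
Reagents that add atoms: none
Why: Williamson ether synthesis, the alkoxide of 4 displacing iodide from the primary carbon of 5 by SN2.

Step 4
Reactants: 6 tributyl{[(4-methoxybenzyl)oxy]methyl}stannane; 3 2,6,6-trimethyl-3-(2-methylpropoxy)cyclohex-2-en-1-one
Product: 9 3-{[(4-methoxybenzyl)oxy]methyl}-2,4,4-trimethylcyclohex-2-en-1-one, via alkoxymethyllithium 7 (not isolated), via lithium alkoxide adduct 8 (not isolated)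
Conditions: n-BuLi, THF, −78 °C; 3, −78 → 0 °C; then 1 M aq. HCl, rt
Reagents that add atoms: water, O
Why: Tin–lithium exchange gives the α-alkoxy organolithium 7, which adds 1,2 to the vinylogous ester carbonyl, and aqueous acid then hydrolyses the enol ether with loss of the tertiary hydroxyl (Stork–Danheiser transposition), so that C7 ends on the carbon next to the gem-dimethyl carbon and the carbonyl at the future C4.

Step 5
Reactants: 9 3-{[(4-methoxybenzyl)oxy]methyl}-2,4,4-trimethylcyclohex-2-en-1-one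
Product: 11 3-{[(4-methoxybenzyl)oxy]methyl}-2,4,4-trimethylcyclohexa-2,5-dien-1-one, via silyl dienol ether 10 (not isolated)
Conditions: LiN(i-Pr)2, Me3SiCl, THF, −78 °C; then Pd(OAc)2 (1.1 equiv), MeCN, rt
Reagents that add atoms: none
Why: Saegusa–Ito dehydrogenation: kinetic α′-deprotonation (the γ ring carbon is quaternary) and silylation give 10, from which divalent palladium forms an oxa-π-allyl complex that undergoes β-hydride elimination to the cross-conjugated dienone.

**Key addition, both antipodes (steps 6–7)**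

Step 6
Reactants: 11 3-{[(4-methoxybenzyl)oxy]methyl}-2,4,4-trimethylcyclohexa-2,5-dien-1-one; 12 (1,3-dioxolan-2-ylmethyl)magnesium bromide
Product: 14 (5S)-5-(1,3-dioxolan-2-ylmethyl)-3-{[(4-methoxybenzyl)oxy]methyl}-2,4,4-trimethylcyclohex-2-en-1-one, via bromomagnesium dienolate 13 (not isolated)
Conditions: CuBr·SMe2 (5 mol %), 1-[2-(diphenylphosphino)ferrocenyl]ethyldicyclohexylphosphine (Josiphos, 6 mol %, enantiomer giving 14), t-BuOMe, −78 °C; 12 (0.5 M in THF, 1.3 equiv) by syringe pump; then aq. NH4Cl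
Reagents that add atoms: none
Why: Transmetalation of 12 to the monovalent copper–diphosphine complex gives a chiral alkylcopper–magnesium species that π-binds the disubstituted C5=C6 alkene of 11 (enone numbering), adds oxidatively to a trivalent copper σ-complex at C5 and reductively eliminates to form the C5–CH2 bond and the magnesium dienolate 13, which is protonated on work-up. The closest known reaction type is the copper/ferrocenyl-diphosphine-catalysed conjugate addition of Grignard reagents to cyclohexenones and to 4,4-disubstituted cyclohexa-2,5-dienones. No ring is closed. The new stereocentre at C5 (C2 of ring A) is controlled by the ligand alone, which selects one enantiotopic face of the planar, achiral dienone beside the gem-dimethyl carbon. Three selectivities are needed: site selectivity, secured because the other enone is tetrasubstituted with a fully substituted β-carbon; 1,4 over 1,2 addition, secured by the copper catalyst, the low temperature and the slow addition that keeps free Grignard reagent scarce; and face selectivity, secured by the chiral diphosphine.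

Step 7
Reactants: 11 3-{[(4-methoxybenzyl)oxy]methyl}-2,4,4-trimethylcyclohexa-2,5-dien-1-one; 12 (1,3-dioxolan-2-ylmethyl)magnesium bromide
Product: 16 (5R)-5-(1,3-dioxolan-2-ylmethyl)-3-{[(4-methoxybenzyl)oxy]methyl}-2,4,4-trimethylcyclohex-2-en-1-one, via bromomagnesium dienolate 15 (not isolated)
Conditions: CuBr·SMe2 (5 mol %), 1-[2-(diphenylphosphino)ferrocenyl]ethyldicyclohexylphosphine (Josiphos, 6 mol %, enantiomer giving 16), t-BuOMe, −78 °C; 12 (0.5 M in THF, 1.3 equiv) by syringe pump; then aq. NH4Cl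
Reagents that add atoms: none
Why: The same copper-catalysed conjugate addition as step 6 with the mirror-image ligand, which must select the opposite face of the achiral dienone and so set the (5R) centre needed for ring B.

**Ring A sulfone (steps 8–14)**

Step 8
Reactants: 14 (5S)-5-(1,3-dioxolan-2-ylmethyl)-3-{[(4-methoxybenzyl)oxy]methyl}-2,4,4-trimethylcyclohex-2-en-1-one
Product: 17 (1RS,5R)-5-(1,3-dioxolan-2-ylmethyl)-3-{[(4-methoxybenzyl)oxy]methyl}-2,4,4-trimethylcyclohex-2-en-1-ol (both C1 epimers)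
Conditions: NaBH4, CeCl3·7H2O, MeOH, 0 °C
Reagents that add atoms: none
Why: Luche 1,2-reduction of the enone; the carbinol centre forms without control, which is immaterial because it is removed in step 9, and C5 is untouched (its descriptor changes only through the priority rules).

Step 9
Reactants: 17 (1RS,5R)-5-(1,3-dioxolan-2-ylmethyl)-3-{[(4-methoxybenzyl)oxy]methyl}-2,4,4-trimethylcyclohex-2-en-1-ol
Product: 19 2-{[(1R)-3-{[(4-methoxybenzyl)oxy]methyl}-2,2,4-trimethylcyclohex-3-en-1-yl]methyl}-1,3-dioxolane, via allylic mesylate 18 (not isolated)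
Conditions: MsCl, Et3N, THF, −30 °C; then LiBHEt3 (4 equiv), −30 °C → rt
Reagents that add atoms: none
Why: Sulfonylation of the allylic alcohol and SN2 displacement by the strongly nucleophilic, weakly basic LiBHEt3; hydride should enter at the secondary carbon (C4 of ring A) because the other allylic terminus is fully substituted and shielded by the gem-dimethyl carbon, so the C5=C6 alkene stays in place and the C2 centre is not involved.

Step 10
Reactants: 19 2-{[(1R)-3-{[(4-methoxybenzyl)oxy]methyl}-2,2,4-trimethylcyclohex-3-en-1-yl]methyl}-1,3-dioxolane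
Product: 20 2-[(1R)-3-{[(4-methoxybenzyl)oxy]methyl}-2,2,4-trimethylcyclohex-3-en-1-yl]acetaldehyde
Conditions: 1 M aq. HCl, THF, rt
Reagents that add atoms: water, O
Why: Acid-catalysed acetal hydrolysis; the 4-methoxybenzyl ether and the tetrasubstituted alkene should tolerate dilute aqueous acid, and the stereocentre is β to the new carbonyl and cannot epimerise.

Step 11
Reactants: 20 2-[(1R)-3-{[(4-methoxybenzyl)oxy]methyl}-2,2,4-trimethylcyclohex-3-en-1-yl]acetaldehyde
Product: 21 4-methoxybenzyl [(5R)-2,6,6-trimethyl-5-(3-methylbut-2-en-1-yl)cyclohex-1-en-1-yl]methyl ether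
Conditions: i-PrPPh3I, n-BuLi, THF, 0 °C; then 20, −78 °C → rt
Reagents that add atoms: isopropyltriphenylphosphonium iodide, CC(C)[P+](c1ccccc1)(c1ccccc1)c1ccccc1.[I-]
Why: Wittig olefination with the non-stabilised isopropylidene ylide builds the prenyl group; the new alkene carries two identical methyl groups, so no E/Z question arises.

Step 12
Reactants: 21 4-methoxybenzyl [(5R)-2,6,6-trimethyl-5-(3-methylbut-2-en-1-yl)cyclohex-1-en-1-yl]methyl ether
Product: 22 [(5R)-2,6,6-trimethyl-5-(3-methylbut-2-en-1-yl)cyclohex-1-en-1-yl]methanol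
Conditions: DDQ, CH2Cl2/pH 7 buffer, 0 °C
Reagents that add atoms: none
Why: Oxidative cleavage of the 4-methoxybenzyl ether by DDQ (benzylic hydride abstraction, hydrolysis of the oxocarbenium ion) under buffered neutral conditions that should leave the allylic C7–O bond and both alkenes intact.

Step 13
Reactants: 22 [(5R)-2,6,6-trimethyl-5-(3-methylbut-2-en-1-yl)cyclohex-1-en-1-yl]methanol
Product: 23 2-({[(5R)-2,6,6-trimethyl-5-(3-methylbut-2-en-1-yl)cyclohex-1-en-1-yl]methyl}sulfanyl)-1,3-benzothiazole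
Conditions: 1,3-benzothiazole-2-thiol, PPh3, DIAD, THF, 0 °C → rt
Reagents that add atoms: 1,3-benzothiazole-2-thiol, Sc1nc2ccccc2s1
Why: Mitsunobu thioetherification, the primary allylic alcohol being activated as its oxyphosphonium salt and displaced at C7 by the acidic heteroaryl thiol.

Step 14
Reactants: 23 2-({[(5R)-2,6,6-trimethyl-5-(3-methylbut-2-en-1-yl)cyclohex-1-en-1-yl]methyl}sulfanyl)-1,3-benzothiazole
Product: 24 2-({[(5R)-2,6,6-trimethyl-5-(3-methylbut-2-en-1-yl)cyclohex-1-en-1-yl]methyl}sulfonyl)-1,3-benzothiazole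
Conditions: (NH4)6Mo7O24·4H2O (10 mol %), 30% aq. H2O2, EtOH, 0 °C → rt
Reagents that add atoms: hydrogen peroxide, OO
Why: Molybdate-catalysed oxidation of sulfide to sulfone with hydrogen peroxide, which is chemoselective for sulfur over tri- and tetrasubstituted alkenes.

**Ring B sulfone (steps 15–24)**

Step 15
Reactants: 16 (5R)-5-(1,3-dioxolan-2-ylmethyl)-3-{[(4-methoxybenzyl)oxy]methyl}-2,4,4-trimethylcyclohex-2-en-1-one
Product: 25 (1RS,5S)-5-(1,3-dioxolan-2-ylmethyl)-3-{[(4-methoxybenzyl)oxy]methyl}-2,4,4-trimethylcyclohex-2-en-1-ol (both C1 epimers)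
Conditions: NaBH4, CeCl3·7H2O, MeOH, 0 °C
Reagents that add atoms: none
Why: Luche 1,2-reduction as in step 8; the transient carbinol centre is removed in step 16.

Step 16
Reactants: 25 (1RS,5S)-5-(1,3-dioxolan-2-ylmethyl)-3-{[(4-methoxybenzyl)oxy]methyl}-2,4,4-trimethylcyclohex-2-en-1-ol
Product: 27 2-{[(1S)-3-{[(4-methoxybenzyl)oxy]methyl}-2,2,4-trimethylcyclohex-3-en-1-yl]methyl}-1,3-dioxolane, via allylic mesylate 26 (not isolated)
Conditions: MsCl, Et3N, THF, −30 °C; then LiBHEt3 (4 equiv), −30 °C → rt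
Reagents that add atoms: none
Why: Sulfonylation and SN2 hydride displacement as in step 9, with hydride entering at the unhindered secondary allylic carbon so that the C5′=C6′ alkene is retained.

Step 17
Reactants: 27 2-{[(1S)-3-{[(4-methoxybenzyl)oxy]methyl}-2,2,4-trimethylcyclohex-3-en-1-yl]methyl}-1,3-dioxolane
Product: 29 2-[(1S)-3-{[(4-methoxybenzyl)oxy]methyl}-2,2,4-trimethylcyclohex-3-en-1-yl]ethan-1-ol, via aldehyde 28 (not isolated)
Conditions: 1 M aq. HCl, THF, rt; then NaHCO3 to pH 8, NaBH4, EtOH, 0 °C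
Reagents that add atoms: water, O
Why: Acetal hydrolysis as in step 10, followed in the same flask after neutralisation by borohydride reduction of the aldehyde to the primary alcohol.

Step 18
Reactants: 29 2-[(1S)-3-{[(4-methoxybenzyl)oxy]methyl}-2,2,4-trimethylcyclohex-3-en-1-yl]ethan-1-ol
Product: 30 4-methoxybenzyl [(5S)-5-(2-iodoethyl)-2,6,6-trimethylcyclohex-1-en-1-yl]methyl ether
Conditions: I2, PPh3, imidazole, CH2Cl2, 0 °C → rt
Reagents that add atoms: iodine, II
Why: Appel-type iodination, the alcohol being activated as an alkoxyphosphonium iodide and displaced by iodide at the unhindered primary carbon.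

Step 19
Reactants: 30 4-methoxybenzyl [(5S)-5-(2-iodoethyl)-2,6,6-trimethylcyclohex-1-en-1-yl]methyl ether
Product: 31 {2-[(1S)-3-{[(4-methoxybenzyl)oxy]methyl}-2,2,4-trimethylcyclohex-3-en-1-yl]ethyl}triphenylphosphonium iodide
Conditions: PPh3 (1.5 equiv), MeCN, 80 °C
Reagents that add atoms: triphenylphosphine, c1ccc(cc1)P(c1ccccc1)c1ccccc1
Why: SN2 quaternisation of triphenylphosphine by the primary iodide.

Step 20
Reactants: 32 1,3-dihydroxyacetone
Product: 33 1,3-bis{[tert-butyl(dimethyl)silyl]oxy}propan-2-one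
Conditions: t-BuMe2SiCl (2.2 equiv), imidazole, DMF, 0 °C → rt
Reagents that add atoms: tert-butyl(chloro)dimethylsilane, CC(C)(C)[Si](C)(C)Cl
Why: Imidazole-promoted silylation of both primary hydroxyl groups, the monomeric ketone being released from the dimer under the reaction conditions.

Step 21
Reactants: 31 {2-[(1S)-3-{[(4-methoxybenzyl)oxy]methyl}-2,2,4-trimethylcyclohex-3-en-1-yl]ethyl}triphenylphosphonium iodide; 33 1,3-bis{[tert-butyl(dimethyl)silyl]oxy}propan-2-one
Product: 35 4-methoxybenzyl [(5S)-5-{4-[(tert-butyldimethylsilyl)oxy]-3-{[(tert-butyldimethylsilyl)oxy]methyl}but-2-en-1-yl}-2,6,6-trimethylcyclohex-1-en-1-yl]methyl ether, via phosphorus ylide 34 (not isolated)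
Conditions: NaN(SiMe3)2, THF, −78 → 0 °C; then 33, −78 °C → rt
Reagents that add atoms: none
Why: Wittig olefination of the electrophilic α,α′-dioxygenated ketone with the non-stabilised ylide 34; the new trisubstituted alkene bears two identical silyloxymethyl groups, so no geometric isomers arise, and low temperature limits enolisation of the ketone.

Step 22
Reactants: 35 4-methoxybenzyl [(5S)-5-{4-[(tert-butyldimethylsilyl)oxy]-3-{[(tert-butyldimethylsilyl)oxy]methyl}but-2-en-1-yl}-2,6,6-trimethylcyclohex-1-en-1-yl]methyl ether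
Product: 36 [(5S)-5-{4-[(tert-butyldimethylsilyl)oxy]-3-{[(tert-butyldimethylsilyl)oxy]methyl}but-2-en-1-yl}-2,6,6-trimethylcyclohex-1-en-1-yl]methanol
Conditions: DDQ, CH2Cl2/pH 7 buffer, 0 °C
Reagents that add atoms: none
Why: Oxidative removal of the 4-methoxybenzyl ether as in step 12, under neutral conditions to which the silyl ethers are inert.

Step 23
Reactants: 36 [(5S)-5-{4-[(tert-butyldimethylsilyl)oxy]-3-{[(tert-butyldimethylsilyl)oxy]methyl}but-2-en-1-yl}-2,6,6-trimethylcyclohex-1-en-1-yl]methanol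
Product: 37 2-({[(5S)-5-{4-[(tert-butyldimethylsilyl)oxy]-3-{[(tert-butyldimethylsilyl)oxy]methyl}but-2-en-1-yl}-2,6,6-trimethylcyclohex-1-en-1-yl]methyl}sulfanyl)-1,3-benzothiazole
Conditions: 1,3-benzothiazole-2-thiol, PPh3, DIAD, THF, 0 °C → rt
Reagents that add atoms: 1,3-benzothiazole-2-thiol, Sc1nc2ccccc2s1
Why: Mitsunobu thioetherification at the primary allylic C7′ as in step 13.

Step 24
Reactants: 37 2-({[(5S)-5-{4-[(tert-butyldimethylsilyl)oxy]-3-{[(tert-butyldimethylsilyl)oxy]methyl}but-2-en-1-yl}-2,6,6-trimethylcyclohex-1-en-1-yl]methyl}sulfanyl)-1,3-benzothiazole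
Product: 38 2-({[(5S)-5-{4-[(tert-butyldimethylsilyl)oxy]-3-{[(tert-butyldimethylsilyl)oxy]methyl}but-2-en-1-yl}-2,6,6-trimethylcyclohex-1-en-1-yl]methyl}sulfonyl)-1,3-benzothiazole
Conditions: (NH4)6Mo7O24·4H2O (10 mol %), 30% aq. H2O2, EtOH, 0 °C → rt
Reagents that add atoms: hydrogen peroxide, OO
Why: Molybdate-catalysed sulfide-to-sulfone oxidation as in step 14, which should spare the alkenes and the primary silyl ethers.

**Endgame (steps 25–27)**

Step 25
Reactants: 38 2-({[(5S)-5-{4-[(tert-butyldimethylsilyl)oxy]-3-{[(tert-butyldimethylsilyl)oxy]methyl}but-2-en-1-yl}-2,6,6-trimethylcyclohex-1-en-1-yl]methyl}sulfonyl)-1,3-benzothiazole; 39 crocetin dialdehyde (all-E 2,6,11,15-tetramethylhexadeca-2,4,6,8,10,12,14-heptaenedial)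
Product: 41 (2E,4E,6E,8E,10E,12E,14E,16E)-17-[(5S)-5-{4-[(tert-butyldimethylsilyl)oxy]-3-{[(tert-butyldimethylsilyl)oxy]methyl}but-2-en-1-yl}-2,6,6-trimethylcyclohex-1-en-1-yl]-2,6,11,15-tetramethylheptadeca-2,4,6,8,10,12,14,16-octaenal, via 7′Z isomer 40 (not isolated)
Conditions: 38 (1 equiv), 39 (3 equiv), NaN(SiMe3)2 (1.1 equiv, added last), THF, −78 → −20 °C, Ar, dark; H2O; then I2 (cat.), CH2Cl2, rt, diffuse light
Reagents that add atoms: none
Why: Julia–Kocienski olefination, in which the allylic sulfonyl carbanion adds to one formyl group of 39 and Smiles rearrangement with loss of SO2 and benzothiazolone forms C7′=C8′, while excess dialdehyde and Barbier-type addition of base favour mono-olefination; the strained 7′Z isomer 40 expected alongside should be converted to the all-E aldehyde by iodine-catalysed equilibration, any minor unhindered Z isomers being removed on purification.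

Step 26
Reactants: 41 (2E,4E,6E,8E,10E,12E,14E,16E)-17-[(5S)-5-{4-[(tert-butyldimethylsilyl)oxy]-3-{[(tert-butyldimethylsilyl)oxy]methyl}but-2-en-1-yl}-2,6,6-trimethylcyclohex-1-en-1-yl]-2,6,11,15-tetramethylheptadeca-2,4,6,8,10,12,14,16-octaenal; 24 2-({[(5R)-2,6,6-trimethyl-5-(3-methylbut-2-en-1-yl)cyclohex-1-en-1-yl]methyl}sulfonyl)-1,3-benzothiazole
Product: 43 (2R,2′S)-2′-{4-[(tert-butyldimethylsilyl)oxy]-3-{[(tert-butyldimethylsilyl)oxy]methyl}but-2-en-1-yl}-2-(3-methylbut-2-en-1-yl)-β,β-carotene (all-E), via 7Z isomer 42 (not isolated)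
Conditions: 41 (1 equiv), 24 (1.5 equiv), NaN(SiMe3)2 (1.5 equiv, added last), THF, −78 → −20 °C, Ar, dark; H2O; then I2 (cat.), CH2Cl2, rt, diffuse light
Reagents that add atoms: none
Why: Second Julia–Kocienski olefination, now at the remaining formyl group, forming C7=C8; the 7Z isomer 42 should again be converted to the all-E polyene by iodine-catalysed equilibration, and neither stereocentre is near the reacting atoms.

Step 27
Reactants: 43 (2R,2′S)-2′-{4-[(tert-butyldimethylsilyl)oxy]-3-{[(tert-butyldimethylsilyl)oxy]methyl}but-2-en-1-yl}-2-(3-methylbut-2-en-1-yl)-β,β-carotene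
Product: 44 (2R,2′S)-2′-[4-hydroxy-3-(hydroxymethyl)but-2-en-1-yl]-2-(3-methylbut-2-en-1-yl)-β,β-carotene (all-E; target CNP0213288.1)
Conditions: Bu4NF, THF, 0 °C → rt, Ar, dark
Reagents that add atoms: none
Why: Fluoride-mediated cleavage of both primary silyl ethers under near-neutral conditions that the polyene should tolerate; no stereocentre or alkene is touched.

**Compound list**

1 | 4,4-dimethylcyclohexane-1,3-dione | CC1(C)CCC(=O)CC1=O | starting material
2 | 2,4,4-trimethylcyclohexane-1,3-dione | CC1C(=O)CCC(C)(C)C1=O | intermediate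
3 | 2,6,6-trimethyl-3-(2-methylpropoxy)cyclohex-2-en-1-one | CC1=C(OCC(C)C)CCC(C)(C)C1=O | intermediate
4 | (4-methoxyphenyl)methanol | COc1ccc(CO)cc1 | starting material
5 | tributyl(iodomethyl)stannane | CCCC[Sn](CCCC)(CCCC)CI | starting material
6 | tributyl{[(4-methoxybenzyl)oxy]methyl}stannane | CCCC[Sn](CCCC)(CCCC)COCc1ccc(OC)cc1 | intermediate
7 | {[(4-methoxybenzyl)oxy]methyl}lithium | [Li]COCc1ccc(OC)cc1 | intermediate
8 | lithium 1-{[(4-methoxybenzyl)oxy]methyl}-2,6,6-trimethyl-3-(2-methylpropoxy)cyclohex-2-en-1-olate (racemic) | CC1=C(OCC(C)C)CCC(C)(C)C1(O[Li])COCc2ccc(OC)cc2 | intermediate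
9 | 3-{[(4-methoxybenzyl)oxy]methyl}-2,4,4-trimethylcyclohex-2-en-1-one | CC1=C(COCc2ccc(OC)cc2)C(C)(C)CCC1=O | intermediate
10 | {[5-({(4-methoxybenzyl)oxy}methyl)-4,4,6-trimethylcyclohexa-1,5-dien-1-yl]oxy}trimethylsilane | CC1=C(COCc2ccc(OC)cc2)C(C)(C)CC=C1O[Si](C)(C)C | intermediate
11 | 3-{[(4-methoxybenzyl)oxy]methyl}-2,4,4-trimethylcyclohexa-2,5-dien-1-one | CC1=C(COCc2ccc(OC)cc2)C(C)(C)C=CC1=O | intermediate
12 | (1,3-dioxolan-2-ylmethyl)magnesium bromide | Br[Mg]CC1OCCO1 | starting material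
13 | bromo{[(3S)-3-(1,3-dioxolan-2-ylmethyl)-5-{[(4-methoxybenzyl)oxy]methyl}-4,4,6-trimethylcyclohexa-1,5-dien-1-yl]oxy}magnesium | C1(OCCO1)C[C@H]2C=C(O[Mg]Br)C(C)=C(COCc3ccc(OC)cc3)C2(C)C | intermediate
14 | (5S)-5-(1,3-dioxolan-2-ylmethyl)-3-{[(4-methoxybenzyl)oxy]methyl}-2,4,4-trimethylcyclohex-2-en-1-one | C1(OCCO1)C[C@H]2CC(=O)C(C)=C(COCc3ccc(OC)cc3)C2(C)C | intermediate
15 | bromo{[(3R)-3-(1,3-dioxolan-2-ylmethyl)-5-{[(4-methoxybenzyl)oxy]methyl}-4,4,6-trimethylcyclohexa-1,5-dien-1-yl]oxy}magnesium | C1(OCCO1)C[C@@H]2C=C(O[Mg]Br)C(C)=C(COCc3ccc(OC)cc3)C2(C)C | intermediate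
16 | (5R)-5-(1,3-dioxolan-2-ylmethyl)-3-{[(4-methoxybenzyl)oxy]methyl}-2,4,4-trimethylcyclohex-2-en-1-one | C1(OCCO1)C[C@@H]2CC(=O)C(C)=C(COCc3ccc(OC)cc3)C2(C)C | intermediate
17 | (1RS,5R)-5-(1,3-dioxolan-2-ylmethyl)-3-{[(4-methoxybenzyl)oxy]methyl}-2,4,4-trimethylcyclohex-2-en-1-ol | C1(OCCO1)C[C@H]2CC(O)C(C)=C(COCc3ccc(OC)cc3)C2(C)C | intermediate
18 | (1RS,5R)-5-(1,3-dioxolan-2-ylmethyl)-3-{[(4-methoxybenzyl)oxy]methyl}-2,4,4-trimethylcyclohex-2-en-1-yl methanesulfonate | C1(OCCO1)C[C@H]2CC(OS(C)(=O)=O)C(C)=C(COCc3ccc(OC)cc3)C2(C)C | intermediate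
19 | 2-{[(1R)-3-{[(4-methoxybenzyl)oxy]methyl}-2,2,4-trimethylcyclohex-3-en-1-yl]methyl}-1,3-dioxolane | C1(OCCO1)C[C@H]2CCC(C)=C(COCc3ccc(OC)cc3)C2(C)C | intermediate
20 | 2-[(1R)-3-{[(4-methoxybenzyl)oxy]methyl}-2,2,4-trimethylcyclohex-3-en-1-yl]acetaldehyde | O=CC[C@H]1CCC(C)=C(COCc2ccc(OC)cc2)C1(C)C | intermediate
21 | 4-methoxybenzyl [(5R)-2,6,6-trimethyl-5-(3-methylbut-2-en-1-yl)cyclohex-1-en-1-yl]methyl ether | CC(C)=CC[C@H]1CCC(C)=C(COCc2ccc(OC)cc2)C1(C)C | intermediate
22 | [(5R)-2,6,6-trimethyl-5-(3-methylbut-2-en-1-yl)cyclohex-1-en-1-yl]methanol | CC(C)=CC[C@H]1CCC(C)=C(CO)C1(C)C | intermediate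
23 | 2-({[(5R)-2,6,6-trimethyl-5-(3-methylbut-2-en-1-yl)cyclohex-1-en-1-yl]methyl}sulfanyl)-1,3-benzothiazole | CC(C)=CC[C@H]1CCC(C)=C(CSc2nc3ccccc3s2)C1(C)C | intermediate
24 | 2-({[(5R)-2,6,6-trimethyl-5-(3-methylbut-2-en-1-yl)cyclohex-1-en-1-yl]methyl}sulfonyl)-1,3-benzothiazole | CC(C)=CC[C@H]1CCC(C)=C(CS(=O)(=O)c2nc3ccccc3s2)C1(C)C | intermediate
25 | (1RS,5S)-5-(1,3-dioxolan-2-ylmethyl)-3-{[(4-methoxybenzyl)oxy]methyl}-2,4,4-trimethylcyclohex-2-en-1-ol | C1(OCCO1)C[C@@H]2CC(O)C(C)=C(COCc3ccc(OC)cc3)C2(C)C | intermediate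
26 | (1RS,5S)-5-(1,3-dioxolan-2-ylmethyl)-3-{[(4-methoxybenzyl)oxy]methyl}-2,4,4-trimethylcyclohex-2-en-1-yl methanesulfonate | C1(OCCO1)C[C@@H]2CC(OS(C)(=O)=O)C(C)=C(COCc3ccc(OC)cc3)C2(C)C | intermediate
27 | 2-{[(1S)-3-{[(4-methoxybenzyl)oxy]methyl}-2,2,4-trimethylcyclohex-3-en-1-yl]methyl}-1,3-dioxolane | C1(OCCO1)C[C@@H]2CCC(C)=C(COCc3ccc(OC)cc3)C2(C)C | intermediate
28 | 2-[(1S)-3-{[(4-methoxybenzyl)oxy]methyl}-2,2,4-trimethylcyclohex-3-en-1-yl]acetaldehyde | O=CC[C@@H]1CCC(C)=C(COCc2ccc(OC)cc2)C1(C)C | intermediate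
29 | 2-[(1S)-3-{[(4-methoxybenzyl)oxy]methyl}-2,2,4-trimethylcyclohex-3-en-1-yl]ethan-1-ol | OCC[C@@H]1CCC(C)=C(COCc2ccc(OC)cc2)C1(C)C | intermediate
30 | 4-methoxybenzyl [(5S)-5-(2-iodoethyl)-2,6,6-trimethylcyclohex-1-en-1-yl]methyl ether | ICC[C@@H]1CCC(C)=C(COCc2ccc(OC)cc2)C1(C)C | intermediate
31 | {2-[(1S)-3-{[(4-methoxybenzyl)oxy]methyl}-2,2,4-trimethylcyclohex-3-en-1-yl]ethyl}triphenylphosphonium iodide | [I-].C(C[C@@H]1CCC(C)=C(COCc2ccc(OC)cc2)C1(C)C)[P+](c3ccccc3)(c4ccccc4)c5ccccc5 | intermediate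
32 | 1,3-dihydroxyacetone (1,3-dihydroxypropan-2-one) | OCC(=O)CO | starting material
33 | 1,3-bis{[tert-butyl(dimethyl)silyl]oxy}propan-2-one | CC(C)(C)[Si](C)(C)OCC(=O)CO[Si](C)(C)C(C)(C)C | intermediate
34 | {2-[(1S)-3-{[(4-methoxybenzyl)oxy]methyl}-2,2,4-trimethylcyclohex-3-en-1-yl]ethylidene}triphenylphosphorane | C(C[C@@H]1CCC(C)=C(COCc2ccc(OC)cc2)C1(C)C)=P(c3ccccc3)(c4ccccc4)c5ccccc5 | intermediate
35 | 4-methoxybenzyl [(5S)-5-{4-[(tert-butyldimethylsilyl)oxy]-3-{[(tert-butyldimethylsilyl)oxy]methyl}but-2-en-1-yl}-2,6,6-trimethylcyclohex-1-en-1-yl]methyl ether | CC(C)(C)[Si](C)(C)OCC(CO[Si](C)(C)C(C)(C)C)=CC[C@@H]1CCC(C)=C(COCc2ccc(OC)cc2)C1(C)C | intermediate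
36 | [(5S)-5-{4-[(tert-butyldimethylsilyl)oxy]-3-{[(tert-butyldimethylsilyl)oxy]methyl}but-2-en-1-yl}-2,6,6-trimethylcyclohex-1-en-1-yl]methanol | CC(C)(C)[Si](C)(C)OCC(CO[Si](C)(C)C(C)(C)C)=CC[C@@H]1CCC(C)=C(CO)C1(C)C | intermediate
37 | 2-({[(5S)-5-{4-[(tert-butyldimethylsilyl)oxy]-3-{[(tert-butyldimethylsilyl)oxy]methyl}but-2-en-1-yl}-2,6,6-trimethylcyclohex-1-en-1-yl]methyl}sulfanyl)-1,3-benzothiazole | CC(C)(C)[Si](C)(C)OCC(CO[Si](C)(C)C(C)(C)C)=CC[C@@H]1CCC(C)=C(CSc2nc3ccccc3s2)C1(C)C | intermediate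
38 | 2-({[(5S)-5-{4-[(tert-butyldimethylsilyl)oxy]-3-{[(tert-butyldimethylsilyl)oxy]methyl}but-2-en-1-yl}-2,6,6-trimethylcyclohex-1-en-1-yl]methyl}sulfonyl)-1,3-benzothiazole | CC(C)(C)[Si](C)(C)OCC(CO[Si](C)(C)C(C)(C)C)=CC[C@@H]1CCC(C)=C(CS(=O)(=O)c2nc3ccccc3s2)C1(C)C | intermediate
39 | crocetin dialdehyde, (2E,4E,6E,8E,10E,12E,14E)-2,6,11,15-tetramethylhexadeca-2,4,6,8,10,12,14-heptaenedial | O=C/C(C)=C/C=C/C(C)=C/C=C/C=C(C)/C=C/C=C(C)/C=O | starting material
40 | (16Z)-isomer of 41 (7′Z in carotenoid numbering) | O=C/C(C)=C/C=C/C(C)=C/C=C/C=C(C)/C=C/C=C(C)/C=C\C1=C(C)CC[C@@H](CC=C(CO[Si](C)(C)C(C)(C)C)CO[Si](C)(C)C(C)(C)C)C1(C)C | intermediate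
41 | (2E,4E,6E,8E,10E,12E,14E,16E)-17-[(5S)-5-{4-[(tert-butyldimethylsilyl)oxy]-3-{[(tert-butyldimethylsilyl)oxy]methyl}but-2-en-1-yl}-2,6,6-trimethylcyclohex-1-en-1-yl]-2,6,11,15-tetramethylheptadeca-2,4,6,8,10,12,14,16-octaenal | O=C/C(C)=C/C=C/C(C)=C/C=C/C=C(C)/C=C/C=C(C)/C=C/C1=C(C)CC[C@@H](CC=C(CO[Si](C)(C)C(C)(C)C)CO[Si](C)(C)C(C)(C)C)C1(C)C | intermediate
42 | (7Z)-isomer of 43 | CC(C)=CC[C@H]1CCC(C)=C(\C=C/C(C)=C/C=C/C(C)=C/C=C/C=C(C)/C=C/C=C(C)/C=C/C2=C(C)CC[C@@H](CC=C(CO[Si](C)(C)C(C)(C)C)CO[Si](C)(C)C(C)(C)C)C2(C)C)C1(C)C | intermediate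
43 | (2R,2′S)-2′-{4-[(tert-butyldimethylsilyl)oxy]-3-{[(tert-butyldimethylsilyl)oxy]methyl}but-2-en-1-yl}-2-(3-methylbut-2-en-1-yl)-β,β-carotene (all-E) | CC(C)=CC[C@H]1CCC(C)=C(/C=C/C(C)=C/C=C/C(C)=C/C=C/C=C(C)/C=C/C=C(C)/C=C/C2=C(C)CC[C@@H](CC=C(CO[Si](C)(C)C(C)(C)C)CO[Si](C)(C)C(C)(C)C)C2(C)C)C1(C)C | intermediate
44 | (2R,2′S)-2′-[4-hydroxy-3-(hydroxymethyl)but-2-en-1-yl]-2-(3-methylbut-2-en-1-yl)-β,β-carotene (all-E; CNP0213288.1) | CC(C)=CC[C@H]1CCC(C)=C(/C=C/C(C)=C/C=C/C(C)=C/C=C/C=C(C)/C=C/C=C(C)/C=C/C2=C(C)CC[C@@H](CC=C(CO)CO)C2(C)C)C1(C)C | target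

**Step count**

Total step count: 27 (steps 1–5 to the dienone, 6–7 the two key additions, 8–14 ring A sulfone, 15–24 ring B sulfone, 25–27 endgame).

Longest linear sequence: 17 steps (1, 2, 4, 5, 7, 15, 16, 17, 18, 19, 21, 22, 23, 24, 25, 26, 27).

**Steps most likely to fail**

1. Step 6 (and its mirror image, step 7). The addition takes place at a β-carbon beside a quaternary centre and uses a Grignard reagent supplied in THF. It may therefore be sluggish, give way to 1,2-addition, or proceed with poor facial selectivity. Fallback: setting out from 11 and 12, the addition is run without a chiral ligand (CuBr·SMe2 10 mol %, THF, −40 °C; aq. NH4Cl). This should give the racemic enone F1 through the racemic pair of dienolates 13 and 15. Preparative chromatography on a polysaccharide chiral stationary phase then separates F1 into its antipodes, and the route is rejoined at 14 and at 16. Both antipodes are used, so the resolution discards nothing.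

2. Step 9 (and its mirror image, step 16). The allylic sulfonate may eliminate to a ring diene, or ionise so that hydride is delivered with a shift of the alkene out of C5=C6. Fallback: setting out from 17, acetylation (Ac2O, pyridine, DMAP) gives the allylic acetate F2. Pd(PPh3)4 (5 mol %) with NaBH4 in THF then reduces it through a π-allylpalladium intermediate generated by zerovalent palladium, with hydride delivered at the less hindered allylic terminus. The route is rejoined at 19. For ring B the same detour leads from 25 through the enantiomeric allylic acetate F3 to 27.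

3. Step 25 (the same concerns apply to step 26). The hindered sulfonyl carbanion may add incompletely, the benzothiazolyl sulfone may self-condense, or the mono-adduct may react on to the doubly olefinated product. Fallback: setting out from 36, CBr4/PPh3 (CH2Cl2, 0 °C) gives the allylic bromide F4, and PPh3 (toluene, rt) converts it to the phosphonium bromide F5. A Wittig reaction of F5 with excess 39 (NaOMe, CH2Cl2/MeOH, 0 °C → rt), followed by the iodine equilibration, returns to the route at 41 via 40.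

Further compounds
F1 | step 6 | rac-5-(1,3-dioxolan-2-ylmethyl)-3-{[(4-methoxybenzyl)oxy]methyl}-2,4,4-trimethylcyclohex-2-en-1-one | C1(OCCO1)CC2CC(=O)C(C)=C(COCc3ccc(OC)cc3)C2(C)C
F2 | step 9 | (1RS,5R)-5-(1,3-dioxolan-2-ylmethyl)-3-{[(4-methoxybenzyl)oxy]methyl}-2,4,4-trimethylcyclohex-2-en-1-yl acetate | C1(OCCO1)C[C@H]2CC(OC(C)=O)C(C)=C(COCc3ccc(OC)cc3)C2(C)C
F3 | step 9 | (1RS,5S)-5-(1,3-dioxolan-2-ylmethyl)-3-{[(4-methoxybenzyl)oxy]methyl}-2,4,4-trimethylcyclohex-2-en-1-yl acetate | C1(OCCO1)C[C@@H]2CC(OC(C)=O)C(C)=C(COCc3ccc(OC)cc3)C2(C)C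
F4 | step 25 | (5S)-1-(bromomethyl)-5-{4-[(tert-butyldimethylsilyl)oxy]-3-{[(tert-butyldimethylsilyl)oxy]methyl}but-2-en-1-yl}-2,6,6-trimethylcyclohex-1-ene | CC(C)(C)[Si](C)(C)OCC(CO[Si](C)(C)C(C)(C)C)=CC[C@@H]1CCC(C)=C(CBr)C1(C)C
F5 | step 25 | {[(5S)-5-{4-[(tert-butyldimethylsilyl)oxy]-3-{[(tert-butyldimethylsilyl)oxy]methyl}but-2-en-1-yl}-2,6,6-trimethylcyclohex-1-en-1-yl]methyl}triphenylphosphonium bromide | [Br-].CC(C)(C)[Si](C)(C)OCC(CO[Si](C)(C)C(C)(C)C)=CC[C@@H]1CCC(C)=C(C[P+](c2ccccc2)(c2ccccc2)c2ccccc2)C1(C)C
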